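**Plan**

1. Retrosynthesis: at both ends at once, the C2–C3 bond of each 5,6-dihydropyridin-2-one ring and the bond from N1 to the exocyclic cyclobutane carbonyl are cut. This leaves the α-truxillic diacid 2 and two molecules of the iodoalkenyl isocyanide 7; the cyclobutane is then cut into two molecules of the cinnamic acid 1.
2. Enabling feature: each end is an imide in which ring atom N1 carries the ring carbonyl C2 and the exocyclic acyl group, with the C3=C4 alkene next to C2. An isocyanide carbon standing for C2 can accept C3 (as an alkenyl radical) and then a carboxylate oxygen of 2; the O-acyl lactim so formed hands its acyl group to N1, so ring, lactam C=O, conjugated alkene and imide link arise together.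
3. Forward order: the cyclobutane first, by head-to-tail [2+2] photodimerisation of crystalline 1 (the dimerisation mode presumed for the biosynthesis of such cyclobutane amides); then both nitrogen rings in the last step, two-directionally on the centrosymmetric diacid.
4. Stereochemistry: all four stereocentres come from step 1 (E-alkene geometry plus the inversion-related pair in the crystal give the meso pattern: aryl groups trans, acyl groups trans). No strong base is used once the imide exists; the ring alkenes are cis by ring constraint.

Key step: step 6

Remark on the chemistry: the target SMILES encodes the centrosymmetric (meso) α-truxillic pattern, so no absolute stereocontrol is needed; 1 is assumed to crystallise in the head-to-tail α-type packing usual for alkoxycinnamic acids.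

**Route**

Step 1
Reactants: 1 (2E)-3-(3,4-dimethoxyphenyl)prop-2-enoic acid (two molecules)
Product: 2 (1α,2α,3β,4β)-2,4-bis(3,4-dimethoxyphenyl)cyclobutane-1,3-dicarboxylic acid (meso)
Conditions: hν (medium-pressure Hg lamp, Pyrex, λ > 300 nm), finely ground crystals of 1 (from EtOH) stirred as a suspension in water, 20 °C, 48 h; recrystallisation
Reagents that add atoms: none
Why: Topochemical [2+2] photodimerisation: inversion-related head-to-tail neighbours in the crystal lie with parallel alkenes about 4 Å apart, so suprafacial addition keeps aryl and carboxyl trans within each former E-alkene while the inversion centre places the two aryl groups trans and the two carboxyl groups trans, which sets all four stereocentres as the meso α-truxillic pattern.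

Step 2
Reactants: 3 but-3-yn-1-amine
Product: 4 N-(but-3-yn-1-yl)formamide
Conditions: HCO2Et (excess, as solvent), reflux, 12 h; evaporation
Reagents that add atoms: ethyl formate (CCOC=O)
Why: N-Formylation by aminolysis of a formate ester; the terminal alkyne is inert.

Step 3
Reactants: 4 N-(but-3-yn-1-yl)formamide
Product: 5 N-(4-iodobut-3-yn-1-yl)formamide
Conditions: N-iodosuccinimide (1.1 equiv), AgNO3 (10 mol %), acetone, 20 °C, dark, 2 h
Reagents that add atoms: N-iodosuccinimide (O=C1CCC(=O)N1I)
Why: Silver-catalysed electrophilic iodination of a terminal alkyne through the silver acetylide; the secondary formamide should not interfere.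

Step 4
Reactants: 5 N-(4-iodobut-3-yn-1-yl)formamide
Product: 6 N-[(3Z)-4-iodobut-3-en-1-yl]formamide
Conditions: 2-nitrobenzenesulfonyl hydrazide (2.5 equiv), Et3N (5 equiv), THF/i-PrOH 1:1, 23 °C, 16 h, stopped at full conversion of 5
Reagents that add atoms: none
Why: Diimide reduction: diimide released from the sulfonyl hydrazide delivers two hydrogens to the same face of the alkyne in a concerted cyclic transition state, which gives the (Z)-iodoalkene and leaves the C–I bond intact.

Step 5
Reactants: 6 N-[(3Z)-4-iodobut-3-en-1-yl]formamide
Product: 7 (1Z)-1-iodo-4-isocyanobut-1-ene
Conditions: POCl3 (1.1 equiv), Et3N (3 equiv), CH2Cl2, −20 to 0 °C, 1 h; cold aq. Na2CO3 work-up; filtration through basic alumina; stored cold in the dark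
Reagents that add atoms: none
Why: Dehydration of an N-monosubstituted formamide through its O-phosphorylated imidate (Ugi isocyanide synthesis); the amine base is too weak to eliminate HI from the (Z)-iodoalkene.

Step 6
Reactants: 2 (1α,2α,3β,4β)-2,4-bis(3,4-dimethoxyphenyl)cyclobutane-1,3-dicarboxylic acid; 7 (1Z)-1-iodo-4-isocyanobut-1-ene (two molecules)
Product: 10 1,1'-{[(1α,2α,3β,4β)-2,4-bis(3,4-dimethoxyphenyl)cyclobutane-1,3-diyl]dicarbonyl}bis(5,6-dihydropyridin-2(1H)-one) (target CNP0199212.1), via dicesium dicarboxylate 8 (not isolated), via bis(O-acyl lactim) 9 (not isolated)
Conditions: 2 (1.0 equiv), Cs2CO3 (2.0 equiv), Pd(OAc)2 (10 mol %), Xantphos (20 mol %), degassed PhH (0.01 M), argon, blue LEDs (450 nm), 25 °C; 7 (2.4 equiv) in PhH added by syringe pump over 10 h; then 40 °C, 2 h in the dark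
Reagents that add atoms: none
Why: Proposed new method: light-excited zerovalent palladium (from Pd(OAc)2 and Xantphos) should cleave the C3–I bond of 7 by single-electron transfer to an alkenyl radical held near monovalent palladium iodide; the σ-radical at C3 adds to the isocyanide carbon C2 at the end of its own four-atom tether, which forms the C2–C3 bond and the six-membered ring, and the cyclic imidoyl radical recombines with palladium to an imidoyl complex of divalent palladium that takes up a carboxylate of 8, undergoes C–O reductive elimination to the O-acyl lactim 9 and lets the acyl group migrate from O to N1 (Mumm rearrangement), once at each end of the centrosymmetric diacid. The closest known reaction types are the palladium-catalysed imidoylative coupling of organic halides, isocyanides and oxygen nucleophiles (carboxylates give imides by the same O-to-N acyl shift), the visible-light palladium chemistry of vinyl iodides that gives alkenyl radicals, and radical addition to the carbon of isocyanides; what is new is that the isocyanide is tethered to the halide and is attacked in the endo sense. The radical path is chosen on purpose, since a two-electron 1,1-insertion would need a seven-membered chelate that holds a linear Pd–C≡N–C unit, whereas the radical needs only to reach C2. Each ring closes in a 6-endo-dig mode (attack at the terminal carbon of the N≡C unit, N1 inside the ring), and no exo mode competes because radicals do not add to the isocyanide nitrogen. No stereocentre is created; the four cyclobutane stereocentres of 2 stay as set in step 1 because the medium holds only carbonate and carboxylate at room temperature and the acidic imide α-C–H appears only at the very end, and the ring alkene is cis by ring constraint whatever the geometry of the alkenyl radical. The selectivity needed is ring closure before capture of a second isocyanide or of hydrogen, which the short (Z)-tether, high dilution in benzene and slow addition of 7 should secure, and O-capture before further insertion, which the carboxylate kept in excess over free isocyanide should secure.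

**Compound list**

1 | (2E)-3-(3,4-dimethoxyphenyl)prop-2-enoic acid | COc1ccc(/C=C/C(=O)O)cc1OC | starting material
2 | (1α,2α,3β,4β)-2,4-bis(3,4-dimethoxyphenyl)cyclobutane-1,3-dicarboxylic acid (meso) | COc1ccc([C@H]2[C@H](C(=O)O)[C@H](c3ccc(OC)c(OC)c3)[C@H]2C(=O)O)cc1OC | intermediate
3 | but-3-yn-1-amine | C#CCCN | starting material
4 | N-(but-3-yn-1-yl)formamide | O=CNCCC#C | intermediate
5 | N-(4-iodobut-3-yn-1-yl)formamide | O=CNCCC#CI | intermediate
6 | N-[(3Z)-4-iodobut-3-en-1-yl]formamide | O=CNCC/C=C\I | intermediate
7 | (1Z)-1-iodo-4-isocyanobut-1-ene | [C-]#[N+]CC/C=C\I | intermediate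
8 | dicesium (1α,2α,3β,4β)-2,4-bis(3,4-dimethoxyphenyl)cyclobutane-1,3-dicarboxylate | COc1ccc([C@H]2[C@H](C(=O)[O-])[C@H](c3ccc(OC)c(OC)c3)[C@H]2C(=O)[O-])cc1OC.[Cs+].[Cs+] | intermediate
9 | bis(5,6-dihydropyridin-2-yl) (1α,2α,3β,4β)-2,4-bis(3,4-dimethoxyphenyl)cyclobutane-1,3-dicarboxylate | COc1ccc([C@H]2[C@H](C(=O)OC3=NCCC=C3)[C@H](c3ccc(OC)c(OC)c3)[C@H]2C(=O)OC2=NCCC=C2)cc1OC | intermediate
10 | 1,1'-{[(1α,2α,3β,4β)-2,4-bis(3,4-dimethoxyphenyl)cyclobutane-1,3-diyl]dicarbonyl}bis(5,6-dihydropyridin-2(1H)-one) | COc1ccc([C@H]2[C@H](C(=O)N3CCC=CC3=O)[C@H](c3ccc(OC)c(OC)c3)[C@H]2C(=O)N2CCC=CC2=O)cc1OC | target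

**Step count and risks**

Total step count: 6. Longest linear sequence: 5 steps (3 → 4 → 5 → 6 → 7 → 10).

Steps most likely to fail:

1. Step 6 (Proposed new method). What may go wrong: capture of a second isocyanide molecule or of hydrogen by the alkenyl radical before the endo closure, repeated insertion of the unhindered primary isocyanide at palladium, or a slow acyl shift at the hindered cyclobutane carbonyl. Each would give oligomers, reduced material or half-cyclised products. Fallback with known chemistry, setting out from 2 and coming back at 10: 2 would be converted with oxalyl chloride and catalytic DMF in CH2Cl2 (0 to 20 °C) into (1α,2α,3β,4β)-2,4-bis(3,4-dimethoxyphenyl)cyclobutane-1,3-dicarbonyl dichloride F1. Purchased 5,6-dihydropyridin-2(1H)-one (O=C1C=CCCN1) would be deprotonated with LiN(SiMe3)2 in THF at −78 °C and acylated at nitrogen with F1 (inverse addition, −78 °C, short reaction time to avoid epimerisation), which should give 10 directly. In this fallback no ring is closed at the imide stage.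

2. Step 1. What may go wrong: 1 may crystallise in a photostable or differently packed form, or the lattice may lose order at partial conversion, so that the dimerisation stalls or loses its head-to-tail stereocontrol. Fallback, setting out from 1 and coming back at 10: 1 would be converted with oxalyl chloride and catalytic DMF into (2E)-3-(3,4-dimethoxyphenyl)prop-2-enoyl chloride F2. F2 would acylate lithiated 5,6-dihydropyridin-2(1H)-one (LiN(SiMe3)2, THF, −78 °C) to give the monomeric imide 1-[(2E)-3-(3,4-dimethoxyphenyl)prop-2-enoyl]-5,6-dihydropyridin-2(1H)-one F3. Crystalline F3 would then be irradiated (λ > 300 nm, solid state), so that the cyclobutane is formed last by head-to-tail dimerisation of the monomer, as presumed for the biosynthesis, to give 10. The stereochemical outcome would then rest on the crystal packing of F3 instead of that of 1.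

3. Step 4. What may go wrong: over-reduction of the iodoalkene to the iodoalkane, or incomplete conversion, which would leave mixtures that are hard to separate and would lower the Z purity that reaches step 6. Fallback, setting out from 4 and coming back at 6 (compound 5 is bypassed): copper-catalysed hydroboration of 4 (B2pin2, CuCl, NaOt-Bu, Xantphos, MeOH, THF, 20 °C) should give N-[(3E)-4-(4,4,5,5-tetramethyl-1,3,2-dioxaborolan-2-yl)but-3-en-1-yl]formamide F4. Treatment of F4 with ICl (CH2Cl2, −78 °C) and then NaOMe in MeOH should give 6 with inversion of alkene geometry, by anti addition of I–Cl followed by anti elimination of boron and chloride. The Z geometry would then come from this addition–elimination sequence and not from a syn hydrogen transfer.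

**Further compounds**

F1 | step 6 | (1α,2α,3β,4β)-2,4-bis(3,4-dimethoxyphenyl)cyclobutane-1,3-dicarbonyl dichloride | COc1ccc([C@H]2[C@H](C(Cl)=O)[C@H](c3ccc(OC)c(OC)c3)[C@H]2C(Cl)=O)cc1OC
F2 | step 1 | (2E)-3-(3,4-dimethoxyphenyl)prop-2-enoyl chloride | COc1ccc(/C=C/C(Cl)=O)cc1OC
F3 | step 1 | 1-[(2E)-3-(3,4-dimethoxyphenyl)prop-2-enoyl]-5,6-dihydropyridin-2(1H)-one | COc1ccc(/C=C/C(=O)N2CCC=CC2=O)cc1OC
F4 | step 4 | N-[(3E)-4-(4,4,5,5-tetramethyl-1,3,2-dioxaborolan-2-yl)but-3-en-1-yl]formamide | O=CNCC/C=C/B1OC(C)(C)C(C)(C)O1
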